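Beside the neighbour flask, a warmer repeat of south-west, I wrote this note for whoever took over the bench, and I asked of each flask how many half-lives of ring closing fitted into its run.

    substrate ⇌ ring (K1 = 0.92, k1 = 0.0231 /s, Ea1 = 78.0 kJ/mol, ΔH1 = −66.0 kJ/mol)
    substrate + substrate ⇌ open dimer (K2 = 1.49 /M, k2 = 0.183 /M/s, Ea2 = 40.0 kJ/mol, ΔH2 = 1.00 kJ/mol)
    2 substrate → homo dimer (k3 = 1.58 × 10⁻⁴ /M/s, Ea3 = 73.0 kJ/mol)
    (constants at 25 °C)

| setting | north-east | north | east | south-west |
|---|---|---|---|---|
| substrate | 0.30 M | 0.30 M | 0.30 M | 0.30 M |
| temperature | 65 °C | 45 °C | 85 °C | 25 °C |
| time | 1.5 min | 1.5 min | 1.5 min | 1.5 min |

* which flask leads in amount of ring, in percent of the substrate charged ("all alike" within 1.5 percentage points) (north-east / north / east / south-west / all alike)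
* how much ring is there at the end, in percent of the substrate charged: north-east
* how much ring is there at the end, in percent of the substrate charged: north
* how much ring is there at the end, in percent of the substrate charged: east
* how much ring is there at the end, in percent of the substrate charged: south-west

- in percentages every species weighs as the substrate in it: one open dimer or homo dimer counts as two
- for a step with 2 of a species take k times the square, and two of it per event
- the constants hold at 25 °C; other temperatures follow from the activation energies and enthalpies

In south-west the forward constant 0.0231 /s and the reverse constant 0.0251 /s added up, so substrate and ring relaxed towards each other with a half-life of 0.240 min. The run then came to 6.26: that is the count, the asked time divided by the relaxation half-life. By ring closing taken alone, such a count left 1.31% of the way to go, so I treated the flask as nearly balanced. I set ring at the constant times substrate, put open dimer at its own equilibrium and left homo dimer aside. The charge then divided into a substrate fraction of 43.3% and a ring fraction of 39.9%, and the remaining gap brought my figure for south-west to 39.4%.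

East was the other end. Forward ring closing ran 190 times faster there, but the constant fell to 0.0106, so the half-life was 0.00162 s and the count 55500. I expected ring in east to follow substrate at that constant, which is thermodynamic control. So the note said: do not wait on south-west, whose half-life was shorter than the run, and do not warm it, since the constant in east was smaller than in south-west.

The forecast named south-west as leader with 38.6% of ring, below my figure, then gave 9.95% for north, 2.25% for north-east and 0.485% for east, holding that “In the hotter flasks ring is fully equilibrated”.

South-west led with 38.4% of ring, against 9.95% in north, 2.25% in north-east and 0.485% in east, so the forecast stood. In south-west, with a count of 6.26, the length of the run was not what held ring down, for ten times as long gave 39.3%; what held it was the reverse step, ring to substrate, for with that step struck out ring reached 78.2%. East, with its count of 55500, showed ring over substrate at 0.0106 against the constant 0.0106, and striking out the same reverse step took its ring from 0.485% to 99.9%.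

The rate constants are those of an exercise; the flask was simulated.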